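## Retrosynthetic overview

- The route rests on ring A: its C5 and C8 oxygens are para, and C8a, the carbon bonded to O1, lies between C8 and C4a. Ring A can therefore pass through a 2-acyl-1,4-benzoquinone in which C8a is the one carbon β to both the C5 carbonyl and the C4 ketone.
- O1–C8a is disconnected last and closes ring C, the only ring that is made. The tribenzylated 5,8-dihydroxyflavone comes from a 1-(4-benzyloxy-2,5-dihydroxyphenyl)-2-methoxy-3-aryl-1,3-dione by Ag2O oxidation and addition of the enol oxygen; 8-O-methylation and hydrogenolysis follow.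
- The diketone comes from aldol addition and oxidation (C2–C3 bond) between a bis-silylated ring A methoxymethyl ketone and 2,4-bis(benzyloxy)-5-methoxybenzaldehyde. The ketone comes from an aryl bromide and the Weinreb amide of methoxyacetic acid (C4–C4a bond).
- Ring A is made from 2-(benzyloxy)phenol by para-oxidation, reduction, silylation and bromination. Ring B is made from isovanillin benzyl ether by Baeyer–Villiger oxidation, benzylation and Vilsmeier formylation.
- Rings A and B are bought as arenes; no stereocentre remains in the target.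

Key step: step 12

Remark: the 2-methoxy-1,3-diketones are drawn as diketo forms; they are racemic and partly enolised at the methoxy-bearing carbon, which ends as sp2 C3 of the flavone. 3-(Benzyloxy)-4-methoxybenzaldehyde (the benzyl ether of isovanillin) is taken as commercial.

## Route

Step 1
Reactants: 1 2-(benzyloxy)phenol
Product: 3 2-(benzyloxy)benzene-1,4-diol, via 2-(benzyloxy)-1,4-benzoquinone 2 (not isolated)
Conditions: K2[ON(SO3)2] (2.2 equiv), KH2PO4, H2O/acetone, 0 °C to rt; extract into EtOAc; then aq Na2S2O4, rt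
Reagents that add atoms: Fremy's salt K2[ON(SO3)2], [K+].[K+].[O]N(S(=O)(=O)[O-])S(=O)(=O)[O-]
Why: Teuber oxidation, in which the nitrosodisulfonate radical converts a phenol with a free para position into the 1,4-benzoquinone, followed by dithionite reduction of the extracted quinone, which should leave the benzyl ether untouched.

Step 2
Reactants: 3 2-(benzyloxy)benzene-1,4-diol
Product: 4 2-(benzyloxy)-1,4-bis(triisopropylsilyloxy)benzene
Conditions: iPr3SiCl (2.4 equiv), imidazole (5 equiv), DMF, rt, argon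
Reagents that add atoms: chlorotriisopropylsilane, CC(C)[Si](Cl)(C(C)C)C(C)C
Why: Silylation of phenols with a silyl chloride and imidazole; the bulky triisopropylsilyl group is chosen because it resists silyl shifts in the later aryllithium and enolate and is removed by fluoride without acid.

Step 3
Reactants: 4 2-(benzyloxy)-1,4-bis(triisopropylsilyloxy)benzene
Product: 5 1-(benzyloxy)-4-bromo-2,5-bis(triisopropylsilyloxy)benzene
Conditions: NBS (1.05 equiv), MeCN, 0 °C to rt, dark
Reagents that add atoms: N-bromosuccinimide, O=C1CCC(=O)N1Br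
Why: Electrophilic aromatic bromination; the carbon para to benzyloxy and ortho to one silyloxy group is the only one activated by two oxygens and not flanked by two substituents, so one bromide is expected.

Step 4
Reactants: 6 methoxyacetyl chloride; 7 N,O-dimethylhydroxylamine hydrochloride
Product: 8 N,2-dimethoxy-N-methylacetamide
Conditions: Et3N (2.2 equiv), CH2Cl2, 0 °C to rt
Reagents that add atoms: none
Why: N-acylation of an amine by an acid chloride (Weinreb amide formation).

Step 5
Reactants: 5 1-(benzyloxy)-4-bromo-2,5-bis(triisopropylsilyloxy)benzene; 8 N,2-dimethoxy-N-methylacetamide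
Product: 10 1-[4-(benzyloxy)-2,5-bis(triisopropylsilyloxy)phenyl]-2-methoxyethan-1-one, via aryllithium 9 (not isolated)
Conditions: n-BuLi (1.05 equiv), THF, −78 °C, 15 min; then 8 (1.3 equiv), −78 to −40 °C; AcOH quench
Reagents that add atoms: none
Why: Bromine–lithium exchange followed by Weinreb ketone synthesis, in which the N-methoxy-N-methyl amide stops the addition at the ketone; at −78 °C the aryllithium next to the bulky silyloxy group should be trapped before any silyl migration.

Step 6
Reactants: 11 3-(benzyloxy)-4-methoxybenzaldehyde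
Product: 13 3-(benzyloxy)-4-methoxyphenol, via aryl formate 12 (not isolated)
Conditions: mCPBA (1.3 equiv), CH2Cl2, rt; then K2CO3 (cat.), MeOH, rt
Reagents that add atoms: 3-chloroperbenzoic acid, O=C(OO)c1cccc(Cl)c1
Why: Baeyer–Villiger (Dakin-type) oxidation of an electron-rich benzaldehyde, in which the para-methoxyaryl group migrates to oxygen, followed by methanolysis of the aryl formate.

Step 7
Reactants: 13 3-(benzyloxy)-4-methoxyphenol
Product: 14 2,4-bis(benzyloxy)-1-methoxybenzene
Conditions: BnBr (1.1 equiv), K2CO3 (1.5 equiv), DMF, 50 °C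
Reagents that add atoms: benzyl bromide, BrCc1ccccc1
Why: Williamson ether synthesis on a phenoxide.

Step 8
Reactants: 14 2,4-bis(benzyloxy)-1-methoxybenzene
Product: 16 2,4-bis(benzyloxy)-5-methoxybenzaldehyde, via iminium chloride 15 (not isolated)
Conditions: POCl3 (1.3 equiv), DMF, 0 to 60 °C; then ice-water, rt
Reagents that add atoms: N,N-dimethylformamide, CN(C)C=O; water, O
Why: Vilsmeier–Haack formylation; the chloroiminium ion should attack the carbon para to one benzyloxy group and ortho to the other, since the carbon between the two benzyloxy groups is blocked, and benzyl ethers tolerate the conditions.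

Step 9
Reactants: 10 1-[4-(benzyloxy)-2,5-bis(triisopropylsilyloxy)phenyl]-2-methoxyethan-1-one; 16 2,4-bis(benzyloxy)-5-methoxybenzaldehyde
Product: 18 1-[4-(benzyloxy)-2,5-bis(triisopropylsilyloxy)phenyl]-3-[2,4-bis(benzyloxy)-5-methoxyphenyl]-3-hydroxy-2-methoxypropan-1-one (mixture of racemic syn and anti diastereomers), via lithium enolate 17 (not isolated)
Conditions: LiN(SiMe3)2 (1.05 equiv), THF, −78 °C; then 16, −78 °C; AcOH quench at −78 °C
Reagents that add atoms: none
Why: Aldol addition of the chelated lithium Z-enolate of the α-methoxy ketone with a cold quench; the two new stereocentres form without control, which does not matter because the carbinol is oxidised in step 10 and the methoxy-bearing carbon ends as sp2 C3.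

Step 10
Reactants: 18 the aldol adduct (diastereomer mixture)
Product: 19 1-[4-(benzyloxy)-2,5-bis(triisopropylsilyloxy)phenyl]-3-[2,4-bis(benzyloxy)-5-methoxyphenyl]-2-methoxypropane-1,3-dione (racemic)
Conditions: Dess–Martin periodinane (1.5 equiv), CH2Cl2, 0 °C to rt
Reagents that add atoms: none
Why: Dess–Martin oxidation of a β-hydroxy ketone to the 1,3-diketone under mild conditions that should leave aryl silyl and benzyl ethers intact; the remaining stereocentre is enolisable and racemic.

Step 11
Reactants: 19 the bis-silylated 1,3-diketone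
Product: 20 1-[4-(benzyloxy)-2,5-dihydroxyphenyl]-3-[2,4-bis(benzyloxy)-5-methoxyphenyl]-2-methoxypropane-1,3-dione (racemic)
Conditions: Bu4NF (2.2 equiv), AcOH (2.5 equiv), degassed THF, 0 °C, argon; pH 6 buffer work-up; used at once
Reagents that add atoms: none
Why: Fluoride cleavage of aryl silyl ethers, buffered with acetic acid so that neither phenoxide nor strong acid is present and the ortho-hydroxy diketone is not driven to dehydrative ring closure.

Step 12
Reactants: 20 1-[4-(benzyloxy)-2,5-dihydroxyphenyl]-3-[2,4-bis(benzyloxy)-5-methoxyphenyl]-2-methoxypropane-1,3-dione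
Product: 23 7-(benzyloxy)-2-[2,4-bis(benzyloxy)-5-methoxyphenyl]-5,8-dihydroxy-3-methoxy-4H-chromen-4-one, via acylquinone 21 (not isolated), via flavone-5,8-quinone 22 (not isolated)
Conditions: Ag2O (3 equiv), Na2SO4, CH2Cl2, rt, dark, argon; filter; then aq Na2S2O4, EtOAc, rt
Reagents that add atoms: none
Why: Proposed new method: Ag2O dehydrogenates the free hydroquinone of 20 to acylquinone 21, in which C8a (flavone numbering) is β to both the C5 quinone carbonyl and the C4 ketone; the enol oxygen on the ring B side of the 2-methoxy-1,3-diketone adds to this carbon, and transfer of the C8a proton to the C8 oxygen restores the aromatic ring as the 5,8-dihydroxyflavone. The closest known reaction type is the conjugate addition of oxygen, nitrogen, sulfur and carbon nucleophiles to C3 of 2-acyl-1,4-benzoquinones with rearomatisation to 3-substituted acylhydroquinones; what is new is its intramolecular use with a diketone enol oxygen to build a 4-pyranone. Ring C closes in the 6-endo-trig mode by forming O1–C8a; no stereocentre is formed, and the racemic methoxy-bearing carbon of 20 ends as sp2 C3. Site selectivity comes from the tether, which lets the enol oxygen reach only C8a through a six-membered transition state and not C6 or the benzyloxy-bearing C7, while attack on the C5 carbonyl would give only a reversible hemiketal and the conjugate addition is made irreversible by aromatisation. Chemoselectivity rests on neutral Ag2O, which should oxidise only the free hydroquinone and not the aryl ethers, and on the absence of acid, so that the ortho-hydroxyl of 20 becomes a quinone carbonyl before it can close onto C2 with loss of water. Since 23 is a more electron-rich hydroquinone than 20, the excess oxidant is expected to take it on to quinone 22, and the dithionite stage returns this material to 23.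

Step 13
Reactants: 23 7-(benzyloxy)-2-[2,4-bis(benzyloxy)-5-methoxyphenyl]-5,8-dihydroxy-3-methoxy-4H-chromen-4-one
Product: 24 7-(benzyloxy)-2-[2,4-bis(benzyloxy)-5-methoxyphenyl]-5-hydroxy-3,8-dimethoxy-4H-chromen-4-one
Conditions: MeI (1.05 equiv), K2CO3 (1.1 equiv), degassed acetone, rt, argon
Reagents that add atoms: iodomethane, CI
Why: Williamson methylation with one equivalent of MeI; the 5-OH is hydrogen-bonded to the C4 carbonyl and much less nucleophilic, so the free 8-OH should react selectively, as is usual for 5-hydroxyflavones.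

Step 14
Reactants: 24 7-(benzyloxy)-2-[2,4-bis(benzyloxy)-5-methoxyphenyl]-5-hydroxy-3,8-dimethoxy-4H-chromen-4-one
Product: 25 5,7,2',4'-tetrahydroxy-3,8,5'-trimethoxyflavone
Conditions: H2 (1 atm), 10% Pd/C, EtOAc/MeOH, rt
Reagents that add atoms: none
Why: Catalytic hydrogenolysis of the three aryl benzyl ethers; aryl methyl ethers and the flavone enone should be inert at 1 atm and rt.

## Compound list

1 | 2-(benzyloxy)phenol | Oc1ccccc1OCc1ccccc1 | starting material
2 | 2-(benzyloxy)-1,4-benzoquinone | O=C1C=CC(=O)C(OCc2ccccc2)=C1 | intermediate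
3 | 2-(benzyloxy)benzene-1,4-diol | Oc1ccc(O)c(OCc2ccccc2)c1 | intermediate
4 | 2-(benzyloxy)-1,4-bis(triisopropylsilyloxy)benzene | CC(C)[Si](Oc1ccc(O[Si](C(C)C)(C(C)C)C(C)C)c(OCc2ccccc2)c1)(C(C)C)C(C)C | intermediate
5 | 1-(benzyloxy)-4-bromo-2,5-bis(triisopropylsilyloxy)benzene | CC(C)[Si](Oc1cc(OCc2ccccc2)c(O[Si](C(C)C)(C(C)C)C(C)C)cc1Br)(C(C)C)C(C)C | intermediate
6 | methoxyacetyl chloride | COCC(=O)Cl | starting material
7 | N,O-dimethylhydroxylamine hydrochloride | CNOC.Cl | starting material
8 | N,2-dimethoxy-N-methylacetamide | COCC(=O)N(C)OC | intermediate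
9 | [4-(benzyloxy)-2,5-bis(triisopropylsilyloxy)phenyl]lithium | [Li]c1cc(O[Si](C(C)C)(C(C)C)C(C)C)c(OCc2ccccc2)cc1O[Si](C(C)C)(C(C)C)C(C)C | intermediate
10 | 1-[4-(benzyloxy)-2,5-bis(triisopropylsilyloxy)phenyl]-2-methoxyethan-1-one | COCC(=O)c1cc(O[Si](C(C)C)(C(C)C)C(C)C)c(OCc2ccccc2)cc1O[Si](C(C)C)(C(C)C)C(C)C | intermediate
11 | 3-(benzyloxy)-4-methoxybenzaldehyde | COc1ccc(C=O)cc1OCc1ccccc1 | starting material
12 | 3-(benzyloxy)-4-methoxyphenyl formate | COc1ccc(OC=O)cc1OCc1ccccc1 | intermediate
13 | 3-(benzyloxy)-4-methoxyphenol | COc1ccc(O)cc1OCc1ccccc1 | intermediate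
14 | 2,4-bis(benzyloxy)-1-methoxybenzene | COc1ccc(OCc2ccccc2)cc1OCc1ccccc1 | intermediate
15 | N-[2,4-bis(benzyloxy)-5-methoxybenzylidene]-N-methylmethanaminium chloride | C[N+](C)=Cc1cc(OC)c(OCc2ccccc2)cc1OCc1ccccc1.[Cl-] | intermediate
16 | 2,4-bis(benzyloxy)-5-methoxybenzaldehyde | COc1cc(C=O)c(OCc2ccccc2)cc1OCc1ccccc1 | intermediate
17 | lithium (Z)-1-[4-(benzyloxy)-2,5-bis(triisopropylsilyloxy)phenyl]-2-methoxyethen-1-olate | [Li]O/C(=C\OC)c1cc(O[Si](C(C)C)(C(C)C)C(C)C)c(OCc2ccccc2)cc1O[Si](C(C)C)(C(C)C)C(C)C | intermediate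
18 | 1-[4-(benzyloxy)-2,5-bis(triisopropylsilyloxy)phenyl]-3-[2,4-bis(benzyloxy)-5-methoxyphenyl]-3-hydroxy-2-methoxypropan-1-one (racemic syn and anti mixture) | COC(C(O)c1cc(OC)c(OCc2ccccc2)cc1OCc1ccccc1)C(=O)c1cc(O[Si](C(C)C)(C(C)C)C(C)C)c(OCc2ccccc2)cc1O[Si](C(C)C)(C(C)C)C(C)C | intermediate
19 | 1-[4-(benzyloxy)-2,5-bis(triisopropylsilyloxy)phenyl]-3-[2,4-bis(benzyloxy)-5-methoxyphenyl]-2-methoxypropane-1,3-dione (racemic) | COC(C(=O)c1cc(OC)c(OCc2ccccc2)cc1OCc1ccccc1)C(=O)c1cc(O[Si](C(C)C)(C(C)C)C(C)C)c(OCc2ccccc2)cc1O[Si](C(C)C)(C(C)C)C(C)C | intermediate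
20 | 1-[4-(benzyloxy)-2,5-dihydroxyphenyl]-3-[2,4-bis(benzyloxy)-5-methoxyphenyl]-2-methoxypropane-1,3-dione (racemic) | COC(C(=O)c1cc(O)c(OCc2ccccc2)cc1O)C(=O)c1cc(OC)c(OCc2ccccc2)cc1OCc1ccccc1 | intermediate
21 | 2-(benzyloxy)-5-{3-[2,4-bis(benzyloxy)-5-methoxyphenyl]-2-methoxy-3-oxopropanoyl}-1,4-benzoquinone (racemic) | COC(C(=O)C1=CC(=O)C(OCc2ccccc2)=CC1=O)C(=O)c1cc(OC)c(OCc2ccccc2)cc1OCc1ccccc1 | intermediate
22 | 7-(benzyloxy)-2-[2,4-bis(benzyloxy)-5-methoxyphenyl]-3-methoxy-4H-chromene-4,5,8-trione | COc1cc(C2=C(OC)C(=O)C3=C(O2)C(=O)C(OCc2ccccc2)=CC3=O)c(OCc2ccccc2)cc1OCc1ccccc1 | intermediate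
23 | 7-(benzyloxy)-2-[2,4-bis(benzyloxy)-5-methoxyphenyl]-5,8-dihydroxy-3-methoxy-4H-chromen-4-one | COc1cc(-c2oc3c(O)c(OCc4ccccc4)cc(O)c3c(=O)c2OC)c(OCc2ccccc2)cc1OCc1ccccc1 | intermediate
24 | 7-(benzyloxy)-2-[2,4-bis(benzyloxy)-5-methoxyphenyl]-5-hydroxy-3,8-dimethoxy-4H-chromen-4-one | COc1cc(-c2oc3c(OC)c(OCc4ccccc4)cc(O)c3c(=O)c2OC)c(OCc2ccccc2)cc1OCc1ccccc1 | intermediate
25 | 5,7,2',4'-tetrahydroxy-3,8,5'-trimethoxyflavone | COc1cc(-c2oc3c(OC)c(O)cc(O)c3c(=O)c2OC)c(O)cc1O | target

## Step count and risks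

Total step count: 14. Longest linear sequence: 10 steps (steps 1, 2, 3, 5, 9, 10, 11, 12, 13, 14).

**Step 12 (proposed new method).** The addition of the enol oxygen may be slower than intermolecular consumption of the acylquinone (self-condensation, hydration), or the closed ring may be oxidised further before it rearomatises cleanly. The fallback uses known chemistry, sets out from aldehyde 16 and comes back at 23; it installs the C8 oxygen by para-hydroxylation of a 5-hydroxyflavone.
- Aldehyde 16 would be oxidised (NaClO2, NaH2PO4, 2-methyl-2-butene, t-BuOH/H2O; Pinnick oxidation) to 2,4-bis(benzyloxy)-5-methoxybenzoic acid F1.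
- Part of F1 would be dehydrated (DCC, CH2Cl2) to 2,4-bis(benzyloxy)-5-methoxybenzoic anhydride F2, and part neutralised (NaOH, MeOH) to sodium 2,4-bis(benzyloxy)-5-methoxybenzoate F3.
- Allan–Robinson condensation of commercial 2-methoxy-1-(2,4,6-trihydroxyphenyl)ethanone (COCC(=O)c1c(O)cc(O)cc1O) with F2 and F3 at about 170 °C, then aqueous KOH/EtOH work-up, should give 2-[2,4-bis(benzyloxy)-5-methoxyphenyl]-5,7-dihydroxy-3-methoxy-4H-chromen-4-one F4.
- Benzylation of the more acidic, non-chelated 7-OH (BnBr 1 equiv, K2CO3, acetone) should give 7-(benzyloxy)-2-[2,4-bis(benzyloxy)-5-methoxyphenyl]-5-hydroxy-3-methoxy-4H-chromen-4-one F5.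
- Elbs persulfate oxidation (K2S2O8, aq KOH/pyridine, 0 °C to rt) should hydroxylate para to the 5-OH via potassium 7-(benzyloxy)-2-[2,4-bis(benzyloxy)-5-methoxyphenyl]-5-hydroxy-3-methoxy-4-oxo-4H-chromen-8-yl sulfate F6; hydrolysis (dilute HCl, Na2SO3, 80 °C) gives 23.

**Step 11.** When the hydroxyl ortho to the ketone is set free next to the 1,3-diketone, fluoride or adventitious base may trigger closure of that oxygen onto the ring B carbonyl with loss of water, retro-Claisen cleavage, or uncontrolled air oxidation. The fallback reverses the order of deprotection and diketone formation; it sets out from aldol adduct 18 and comes back at acylquinone 21.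
- Buffered desilylation of 18 (Bu4NF, AcOH, THF, 0 °C) would give 1-[4-(benzyloxy)-2,5-dihydroxyphenyl]-3-[2,4-bis(benzyloxy)-5-methoxyphenyl]-3-hydroxy-2-methoxypropan-1-one F7, which has no 1,3-diketone and cannot dehydrate to a flavone.
- Dess–Martin periodinane (3 equiv, CH2Cl2, rt) would then oxidise the hydroquinone and the carbinol together, giving acylquinone 21 directly; this enters the closure and dithionite stage of step 12 without the free ortho-hydroxy diketone ever being present.

**Step 5.** A silyl group may migrate from oxygen to the lithiated carbon (retro-Brook shift), or the aryllithium may take a proton from the amide. The fallback changes the protecting groups; it sets out from hydroquinone 3 and comes back at ketone 10.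
- 3 would be protected (MOMCl, iPr2NEt, CH2Cl2) as 2-(benzyloxy)-1,4-bis(methoxymethoxy)benzene F8 and brominated para to benzyloxy (NBS, MeCN) to 1-(benzyloxy)-4-bromo-2,5-bis(methoxymethoxy)benzene F9.
- Bromine–lithium exchange (n-BuLi, THF, −78 °C) would give [4-(benzyloxy)-2,5-bis(methoxymethoxy)phenyl]lithium F10, which carries no silyl group and is stabilised by chelation; acylation with 8 gives 1-[4-(benzyloxy)-2,5-bis(methoxymethoxy)phenyl]-2-methoxyethan-1-one F11.
- Acetal cleavage (HCl, MeOH, 40 °C), harmless at the simple ketone stage, would give 1-[4-(benzyloxy)-2,5-dihydroxyphenyl]-2-methoxyethan-1-one F12; silylation (iPr3SiOTf, 2,6-lutidine, CH2Cl2) returns to 10.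

## Further compounds

F1 | step 12 | 2,4-bis(benzyloxy)-5-methoxybenzoic acid | COc1cc(C(=O)O)c(OCc2ccccc2)cc1OCc1ccccc1
F2 | step 12 | 2,4-bis(benzyloxy)-5-methoxybenzoic anhydride | COc1cc(C(=O)OC(=O)c2cc(OC)c(OCc3ccccc3)cc2OCc2ccccc2)c(OCc2ccccc2)cc1OCc1ccccc1
F3 | step 12 | sodium 2,4-bis(benzyloxy)-5-methoxybenzoate | COc1cc(C(=O)[O-])c(OCc2ccccc2)cc1OCc1ccccc1.[Na+]
F4 | step 12 | 2-[2,4-bis(benzyloxy)-5-methoxyphenyl]-5,7-dihydroxy-3-methoxy-4H-chromen-4-one | COc1cc(-c2oc3cc(O)cc(O)c3c(=O)c2OC)c(OCc2ccccc2)cc1OCc1ccccc1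
F5 | step 12 | 7-(benzyloxy)-2-[2,4-bis(benzyloxy)-5-methoxyphenyl]-5-hydroxy-3-methoxy-4H-chromen-4-one | COc1cc(-c2oc3cc(OCc4ccccc4)cc(O)c3c(=O)c2OC)c(OCc2ccccc2)cc1OCc1ccccc1
F6 | step 12 | potassium 7-(benzyloxy)-2-[2,4-bis(benzyloxy)-5-methoxyphenyl]-5-hydroxy-3-methoxy-4-oxo-4H-chromen-8-yl sulfate | COc1cc(-c2oc3c(OS(=O)(=O)[O-])c(OCc4ccccc4)cc(O)c3c(=O)c2OC)c(OCc2ccccc2)cc1OCc1ccccc1.[K+]
F7 | step 11 | 1-[4-(benzyloxy)-2,5-dihydroxyphenyl]-3-[2,4-bis(benzyloxy)-5-methoxyphenyl]-3-hydroxy-2-methoxypropan-1-one (racemic syn and anti mixture) | COC(C(O)c1cc(OC)c(OCc2ccccc2)cc1OCc1ccccc1)C(=O)c1cc(O)c(OCc2ccccc2)cc1O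
F8 | step 5 | 2-(benzyloxy)-1,4-bis(methoxymethoxy)benzene | COCOc1ccc(OCOC)c(OCc2ccccc2)c1
F9 | step 5 | 1-(benzyloxy)-4-bromo-2,5-bis(methoxymethoxy)benzene | COCOc1cc(OCc2ccccc2)c(OCOC)cc1Br
F10 | step 5 | [4-(benzyloxy)-2,5-bis(methoxymethoxy)phenyl]lithium | [Li]c1cc(OCOC)c(OCc2ccccc2)cc1OCOC
F11 | step 5 | 1-[4-(benzyloxy)-2,5-bis(methoxymethoxy)phenyl]-2-methoxyethan-1-one | COCC(=O)c1cc(OCOC)c(OCc2ccccc2)cc1OCOC
F12 | step 5 | 1-[4-(benzyloxy)-2,5-dihydroxyphenyl]-2-methoxyethan-1-one | COCC(=O)c1cc(O)c(OCc2ccccc2)cc1O
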